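**Retrosynthetic overview** (side-chain locants C1'–C16' count from the benzylic carbon)

- The C9' carbinol carbon is bonded directly to alkenyl C10' and, through the single methylene C8', to alkenyl C7'. O–C9'–C8' is therefore a latent B–CH=CH2 unit lying between two alkenyl carbons, and this is what makes the key step possible.
- Key disconnection C8'–C7', with C9'–C10' formed in the same operation: a Pd-catalysed enantioselective conjunctive cross-coupling of a vinyl/dienyl boron ate complex (C8'–C16') with the (E)-alkenyl bromide C7'–C1'–aryl, followed by C–B to C–OH oxidation and desilylation.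
- Bromide half: geranyl acetate supplies C1'–C6' with the E C2'=C3' alkene. The C6' aldehyde is taken to a 2-alkyne, hydrozirconation/bromination sets E C6'=C7'(Br), and the arene is attached at C1' by arylcopper allylation.
- Boron half: sulcatone is converted to an enyne, Zr-catalysed carboalumination sets E C10'=C11', and the alkenyl iodide becomes an alkenylboronic ester; vinyllithium brings C8' and C9'.
- No ring of the target is formed. The benzene ring comes from 2-bromo-6-methylphenol (para-oxidation, reduction, silylation); the only ring made is the temporary dioxaborolane of the boronic ester, which is lost in the oxidation.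

Key step: step 15

Assumption (remark on the chemistry): the (Sp,Sp) antipode of the MandyPhos ligand is taken to give the (R)-configured C9' boronate, by analogy with the known sense of induction for an sp2 migrating group combined with an sp2 electrophile. Should a Mosher analysis of the derived carbinol show the opposite sense, the (Rp,Rp) ligand is used with no other change.

**Route**

Step 1
Reactants: 1 2-bromo-6-methylphenol
Product: 2 2-bromo-6-methyl-1,4-benzoquinone
Conditions: (KO3S)2NO (2.3 equiv), KH2PO4, H2O/acetone, rt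
Reagents that add atoms: Fremy's salt (potassium nitrosodisulfonate), [K+].[K+].[O]N(S(=O)(=O)[O-])S(=O)(=O)[O-]
Why: Teuber oxidation: the nitroxyl radical abstracts the phenolic hydrogen and a second equivalent delivers oxygen to the only free para position, so the 2,6-disubstituted phenol should give the p-quinone alone.

Step 2
Reactants: 2 2-bromo-6-methyl-1,4-benzoquinone
Product: 3 2-bromo-6-methylbenzene-1,4-diol
Conditions: Na2S2O4 (excess), EtOAc/H2O, rt
Reagents that add atoms: none
Why: Dithionite reduction of a quinone to its hydroquinone is fast and leaves the aryl bromide untouched.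

Step 3
Reactants: 3 2-bromo-6-methylbenzene-1,4-diol
Product: 4 [(2-bromo-6-methyl-1,4-phenylene)bis(oxy)]bis(triisopropylsilane)
Conditions: TIPSOTf (2.4 equiv), 2,6-lutidine, CH2Cl2, 0 °C to rt
Reagents that add atoms: triisopropylsilyl triflate, CC(C)[Si](OS(=O)(=O)C(F)(F)F)(C(C)C)C(C)C
Why: O-silylation with a silyl triflate also reaches the hydroxyl flanked by Br and CH3; TIPS ethers should survive the aryllithium at −78 °C, Pd catalysis and cold alkaline peroxide, and are removed by fluoride at the end.

Step 4
Reactants: 5 geranyl acetate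
Product: 6 (E)-5-(3,3-dimethyloxiran-2-yl)-3-methylpent-2-en-1-yl acetate (racemic)
Conditions: mCPBA (1.0 equiv), CH2Cl2, −20 to 0 °C
Reagents that add atoms: mCPBA, OOC(=O)c1cccc(Cl)c1
Why: Prilezhaev epoxidation selects the distal trisubstituted alkene because the 2,3-alkene is deactivated by the allylic acetate; the oxirane stereocentre is destroyed in the next step.

Step 5
Reactants: 6 (E)-5-(3,3-dimethyloxiran-2-yl)-3-methylpent-2-en-1-yl acetate
Product: 8 (E)-6-acetoxy-4-methylhex-4-enal, via vicinal diol 7 (not isolated)
Conditions: H5IO6 (1.1 equiv), THF/H2O, 0 °C to rt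
Reagents that add atoms: none
Why: Acid-mediated epoxide hydrolysis followed by Malaprade glycol cleavage removes the terminal three carbons as acetone and leaves the E C2'=C3' alkene untouched.

Step 6
Reactants: 8 (E)-6-acetoxy-4-methylhex-4-enal
Product: 9 (E)-3-methylhept-2-en-6-yn-1-ol
Conditions: dimethyl (1-diazo-2-oxopropyl)phosphonate (1.3 equiv), K2CO3 (2.5 equiv), MeOH, 0 °C to rt
Reagents that add atoms: Ohira–Bestmann reagent, CC(=O)C(=[N+]=[N-])P(=O)(OC)OC
Why: Seyferth–Gilbert homologation (Ohira–Bestmann variant) converts the aldehyde into the terminal alkyne, and the same carbonate/methanol medium removes the acetate by transesterification.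

Step 7
Reactants: 9 (E)-3-methylhept-2-en-6-yn-1-ol
Product: 11 (E)-3-methyloct-2-en-6-yn-1-ol, via dilithio derivative 10 (not isolated)
Conditions: n-BuLi (2.1 equiv), THF, −78 to 0 °C; MeI (1.05 equiv), 0 °C to rt
Reagents that add atoms: iodomethane, CI
Why: Acetylide alkylation: in the O,C-dianion the acetylide carbon is far more nucleophilic than the lithium alkoxide, so one equivalent of MeI should methylate carbon only.

Step 8
Reactants: 11 (E)-3-methyloct-2-en-6-yn-1-ol
Product: 13 (2E,6E)-7-bromo-3-methylocta-2,6-dien-1-ol, via alkenylzirconocene 12 (not isolated)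
Conditions: Cp2Zr(H)Cl (3.2 equiv), THF, 50 °C; then NBS (2.2 equiv), 0 °C
Reagents that add atoms: N-bromosuccinimide, BrN1C(=O)CCC1=O
Why: Hydrozirconation with the Schwartz reagent adds Zr–H syn across the alkyne, excess hydride at 50 °C equilibrates zirconium onto the less hindered methyl-bearing carbon C7', and bromination of the C–Zr bond with retention should give the E bromide; the trisubstituted alkene does not react.

Step 9
Reactants: 13 (2E,6E)-7-bromo-3-methylocta-2,6-dien-1-ol
Product: 14 (2E,6E)-1,7-dibromo-3-methylocta-2,6-diene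
Conditions: CBr4 (1.2 equiv), PPh3 (1.25 equiv), CH2Cl2, 0 °C
Reagents that add atoms: tetrabromomethane, BrC(Br)(Br)Br
Why: Appel reaction converts the primary allylic alcohol into the bromide under neutral conditions without allylic transposition and without touching the alkenyl bromide.

Step 10
Reactants: 4 [(2-bromo-6-methyl-1,4-phenylene)bis(oxy)]bis(triisopropylsilane); 14 (2E,6E)-1,7-dibromo-3-methylocta-2,6-diene
Product: 17 [2-[(2E,6E)-7-bromo-3-methylocta-2,6-dien-1-yl]-6-methyl-1,4-phenylene]bis(oxy)bis(triisopropylsilane), via aryllithium 15 (not isolated), via arylcopper 16 (not isolated)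
Conditions: 4, n-BuLi (1.05 equiv), THF, −78 °C; CuBr·SMe2 (1.1 equiv), −78 to −40 °C; 14, −78 to 0 °C
Reagents that add atoms: none
Why: Bromine–lithium exchange, transmetallation to copper and SN2 (α) allylic substitution on the primary allylic bromide should give the linear E allyl arene; the alkenyl bromide is inert to arylcopper, and holding the aryllithium at −78 °C suppresses O-to-C silyl migration.

Step 11
Reactants: 18 6-methylhept-5-en-2-one (sulcatone)
Product: 20 6-methylhept-5-en-1-yne, via enol phosphate 19 (not isolated)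
Conditions: LDA (1.1 equiv), THF, −78 °C; ClP(O)(OEt)2 (1.15 equiv), −78 °C to rt; then LDA (2.3 equiv), −78 °C to rt
Reagents that add atoms: none
Why: Kinetic enolisation on the methyl side, O-phosphorylation and base-induced elimination of diethyl phosphate (driven by acetylide formation) is the standard methyl ketone to terminal alkyne conversion.

Step 12
Reactants: 20 6-methylhept-5-en-1-yne
Product: 22 (E)-1-iodo-2,6-dimethylhepta-1,5-diene, via alkenylalane 21 (not isolated)
Conditions: AlMe3 (2.0 equiv), Cp2ZrCl2 (0.25 equiv), CH2Cl2, 0 °C to rt; then I2 (1.2 equiv), THF, −30 to 0 °C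
Reagents that add atoms: trimethylaluminium, C[Al](C)C; iodine, II
Why: Negishi Zr-catalysed carboalumination adds CH3–Al syn across the terminal alkyne with aluminium on the terminal carbon, and iodinolysis with retention should give the E iodide (the future E C10'=C11' alkene); the remote trisubstituted alkene is not carbometallated.

Step 13
Reactants: 23 acenaphthenequinone
Product: 24 cis-1,2-dimethyl-1,2-dihydroacenaphthylene-1,2-diol ("mac diol")
Conditions: AlMe3 (3 equiv), toluene, 0 °C to rt; aq. HCl
Reagents that add atoms: trimethylaluminium, C[Al](C)C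
Why: Two successive 1,2-additions of Al–CH3 to the 1,2-dione; the second methyl should enter anti to the bulky aluminium alkoxide, giving the cis (meso) diol required for a cyclic boronic ester.

Step 14
Reactants: 22 (E)-1-iodo-2,6-dimethylhepta-1,5-diene; 24 cis-1,2-dimethyl-1,2-dihydroacenaphthylene-1,2-diol
Product: 27 (E)-(2,6-dimethylhepta-1,5-dien-1-yl)boronic acid mac ester, via alkenyllithium 25 (not isolated), via boronic acid 26 (not isolated)
Conditions: t-BuLi (2.05 equiv), Et2O, −78 °C; B(OMe)3 (1.5 equiv), −78 °C to rt; 1 M HCl; then 24, MgSO4, CH2Cl2, rt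
Reagents that add atoms: trimethyl borate, COB(OC)OC
Why: Iodine–lithium exchange with retention of alkene geometry, borylation, and condensation of the boronic acid with the cis-diol should give the hindered boronic ester, whose bulk later disfavours direct transmetallation to palladium.

Step 15
Reactants: 27 (E)-(2,6-dimethylhepta-1,5-dien-1-yl)boronic acid mac ester; 17 [2-[(2E,6E)-7-bromo-3-methylocta-2,6-dien-1-yl]-6-methyl-1,4-phenylene]bis(oxy)bis(triisopropylsilane)
Product: 29 (R)-C9' allylic boronic ester, 2-[(2E,6E,9R,10E)-3,7,11,15-tetramethyl-9-(mac-boryl)hexadeca-2,6,10,14-tetraen-1-yl]-6-methyl-1,4-bis(triisopropylsilyloxy)benzene, via boron ate complex 28 (not isolated)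
Conditions: vinyllithium (1.0 equiv, halide-free, from tetravinyltin and n-BuLi), Et2O, 0 °C to rt; solvent exchange to THF; Pd(OAc)2 (3 mol %), (Sp,Sp)-MandyPhos (3.6 mol %), KOTf (2 equiv), 17 (0.85 equiv), 60 °C
Reagents that add atoms: vinyllithium, [Li]C=C (made in the flask from tetravinyltin, C=C[Sn](C=C)(C=C)C=C, and n-butyllithium)
Why: Oxidative addition of Pd(0)/MandyPhos into the C7'–Br bond of 17 (retention of the E geometry) and bromide abstraction by KOTf should give a cationic alkenyl-Pd(II) that binds the unsubstituted B-vinyl group of 28 and, acting as a π-acid, triggers a 1,2-metallate shift in which the dienyl group migrates from boron to C9' anti to palladium while Pd–C8' forms; reductive elimination then makes the C8'–C7' bond. The closest known reaction type is the enantioselective Pd-catalysed conjunctive cross-coupling of bis(alkenyl)borates with C(sp2) electrophiles, which gives α-chiral allylic boronic esters. No ring is closed; the dioxaborolane of the mac ester is only carried along. The C9' stereocentre is set by the catalyst: the chiral ferrocenyl bisphosphine on palladium decides which enantioface of the B-vinyl group is bound and then attacked by the migrating group. The step needs (i) activation of the vinyl and not the dienyl C=C, secured by the steric contrast between an unsubstituted and a β,β-disubstituted alkenyl group, (ii) metallate shift in preference to direct Suzuki–Miyaura transfer, secured by the hindered mac diol on boron and the wide-bite-angle ligand, and (iii) retention of both alkene geometries, which is inherent in oxidative addition/reductive elimination and in alkenyl migration.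

Step 16
Reactants: 29 (R)-C9' allylic boronic ester
Product: 30 (2E,6E,9R,10E)-3,7,11,15-tetramethyl-1-[3-methyl-2,5-bis(triisopropylsilyloxy)phenyl]hexadeca-2,6,10,14-tetraen-9-ol
Conditions: 30% H2O2, 3 M NaOH, THF, 0 °C
Reagents that add atoms: hydrogen peroxide, OO
Why: Boronate oxidation: hydroperoxide adds to boron and C9' migrates from B to O with retention and without allylic transposition, so the (R)-boronate should give the (R)-carbinol; aryl TIPS ethers and trisubstituted alkenes are inert to cold alkaline peroxide.

Step 17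
Reactants: 30 (2E,6E,9R,10E)-3,7,11,15-tetramethyl-1-[3-methyl-2,5-bis(triisopropylsilyloxy)phenyl]hexadeca-2,6,10,14-tetraen-9-ol
Product: 31 2-[(2E,6E,9R,10E)-9-hydroxy-3,7,11,15-tetramethylhexadeca-2,6,10,14-tetraen-1-yl]-6-methylbenzene-1,4-diol (target)
Conditions: TBAF (2.5 equiv), AcOH (2.5 equiv), degassed THF, 0 °C to rt; work-up with aq. Na2S2O4
Reagents that add atoms: none
Why: Fluoride-mediated desilylation cleaves both aryl O–Si bonds (phenoxide leaving groups) under acetic acid buffering without acid, so the ionisable allylic alcohol, the four alkenes and the C9' stereocentre are untouched; exclusion of oxygen and the dithionite wash keep the hydroquinone from oxidising.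

**Compound list**

1 | 2-bromo-6-methylphenol | Cc1cccc(Br)c1O | starting material
2 | 2-bromo-6-methyl-1,4-benzoquinone | CC1=CC(=O)C=C(Br)C1=O | intermediate
3 | 2-bromo-6-methylbenzene-1,4-diol | Cc1cc(O)cc(Br)c1O | intermediate
4 | [(2-bromo-6-methyl-1,4-phenylene)bis(oxy)]bis(triisopropylsilane) | Cc1cc(O[Si](C(C)C)(C(C)C)C(C)C)cc(Br)c1O[Si](C(C)C)(C(C)C)C(C)C | intermediate
5 | geranyl acetate, (E)-3,7-dimethylocta-2,6-dien-1-yl acetate | CC(C)=CCC/C(C)=C/COC(C)=O | starting material
6 | (E)-5-(3,3-dimethyloxiran-2-yl)-3-methylpent-2-en-1-yl acetate (racemic at the oxirane carbon) | CC(=O)OC/C=C(\C)CCC1OC1(C)C | intermediate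
7 | (E)-6,7-dihydroxy-3,7-dimethyloct-2-en-1-yl acetate (racemic) | CC(=O)OC/C=C(\C)CCC(O)C(C)(C)O | intermediate (not isolated)
8 | (E)-6-acetoxy-4-methylhex-4-enal | CC(=O)OC/C=C(\C)CCC=O | intermediate
9 | (E)-3-methylhept-2-en-6-yn-1-ol | C#CCC/C(C)=C/CO | intermediate
10 | dilithio derivative of 9 (lithium alkoxide, lithium acetylide) | [Li]C#CCC/C(C)=C/CO[Li] | intermediate (not isolated)
11 | (E)-3-methyloct-2-en-6-yn-1-ol | CC#CCC/C(C)=C/CO | intermediate
12 | (E)-C7' alkenylzirconocene chloride of the zirconium alkoxide of 11 | C/C(=C\CC/C(C)=C/CO[Zr](Cl)(C1C=CC=C1)C1C=CC=C1)[Zr](Cl)(C1C=CC=C1)C1C=CC=C1 | intermediate (not isolated)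
13 | (2E,6E)-7-bromo-3-methylocta-2,6-dien-1-ol | C/C(Br)=C\CC/C(C)=C/CO | intermediate
14 | (2E,6E)-1,7-dibromo-3-methylocta-2,6-diene | C/C(Br)=C\CC/C(C)=C/CBr | intermediate
15 | [3-methyl-2,5-bis(triisopropylsilyloxy)phenyl]lithium | [Li]c1cc(O[Si](C(C)C)(C(C)C)C(C)C)cc(C)c1O[Si](C(C)C)(C(C)C)C(C)C | intermediate (not isolated)
16 | [3-methyl-2,5-bis(triisopropylsilyloxy)phenyl]copper | [Cu]c1cc(O[Si](C(C)C)(C(C)C)C(C)C)cc(C)c1O[Si](C(C)C)(C(C)C)C(C)C | intermediate (not isolated)
17 | [2-[(2E,6E)-7-bromo-3-methylocta-2,6-dien-1-yl]-6-methyl-1,4-phenylene]bis(oxy)bis(triisopropylsilane) | C/C(Br)=C\CC/C(C)=C/Cc1cc(O[Si](C(C)C)(C(C)C)C(C)C)cc(C)c1O[Si](C(C)C)(C(C)C)C(C)C | intermediate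
18 | 6-methylhept-5-en-2-one (sulcatone) | CC(=O)CCC=C(C)C | starting material
19 | diethyl 6-methylhepta-1,5-dien-2-yl phosphate | C=C(CCC=C(C)C)OP(=O)(OCC)OCC | intermediate (not isolated)
20 | 6-methylhept-5-en-1-yne | C#CCCC=C(C)C | intermediate
21 | [(E)-2,6-dimethylhepta-1,5-dien-1-yl]dimethylalane | C[Al](C)/C=C(\C)CCC=C(C)C | intermediate (not isolated)
22 | (E)-1-iodo-2,6-dimethylhepta-1,5-diene | I/C=C(\C)CCC=C(C)C | intermediate
23 | acenaphthenequinone | O=C1C(=O)c2cccc3cccc1c23 | starting material
24 | cis-1,2-dimethyl-1,2-dihydroacenaphthylene-1,2-diol (mac diol, meso) | C[C@]1(O)c2cccc3cccc(c23)[C@@]1(C)O | intermediate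
25 | [(E)-2,6-dimethylhepta-1,5-dien-1-yl]lithium | [Li]/C=C(\C)CCC=C(C)C | intermediate (not isolated)
26 | (E)-(2,6-dimethylhepta-1,5-dien-1-yl)boronic acid | OB(O)/C=C(\C)CCC=C(C)C | intermediate (not isolated)
27 | (E)-(2,6-dimethylhepta-1,5-dien-1-yl)boronic acid mac ester (mac = cis-1,2-dimethylacenaphthylene-1,2-diolato) | CC(C)=CCC/C(C)=C/B1O[C@@]2(C)c3cccc4cccc(c34)[C@@]2(C)O1 | intermediate
28 | lithium [(E)-2,6-dimethylhepta-1,5-dien-1-yl](vinyl)(mac)borate (mixture of boron epimers) | [Li+].C=C[B-]1(/C=C(\C)CCC=C(C)C)O[C@@]2(C)c3cccc4cccc(c34)[C@@]2(C)O1 | intermediate (not isolated)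
29 | 2-[(2E,6E,9R,10E)-3,7,11,15-tetramethyl-9-(mac-boryl)hexadeca-2,6,10,14-tetraen-1-yl]-6-methyl-1,4-bis(triisopropylsilyloxy)benzene | CC(C)=CCC/C(C)=C/[C@H](B1O[C@@]2(C)c3cccc4cccc(c34)[C@@]2(C)O1)C/C(C)=C/CC/C(C)=C/Cc1cc(O[Si](C(C)C)(C(C)C)C(C)C)cc(C)c1O[Si](C(C)C)(C(C)C)C(C)C | intermediate
30 | (2E,6E,9R,10E)-3,7,11,15-tetramethyl-1-[3-methyl-2,5-bis(triisopropylsilyloxy)phenyl]hexadeca-2,6,10,14-tetraen-9-ol | CC(C)=CCC/C(C)=C/[C@H](O)C/C(C)=C/CC/C(C)=C/Cc1cc(O[Si](C(C)C)(C(C)C)C(C)C)cc(C)c1O[Si](C(C)C)(C(C)C)C(C)C | intermediate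
31 | 2-[(2E,6E,9R,10E)-9-hydroxy-3,7,11,15-tetramethylhexadeca-2,6,10,14-tetraen-1-yl]-6-methylbenzene-1,4-diol | CC(C)=CCC/C(C)=C/[C@H](O)C/C(C)=C/CC/C(C)=C/Cc1cc(O)cc(C)c1O | target

**Step count and risks**

Total step count: 17. Longest linear sequence: 10 steps (steps 4–10, then 15–17, from geranyl acetate).

The three steps most likely to fail:

1. Step 15 (key step). What may go wrong: direct transfer of an alkenyl group from boron to palladium (Suzuki–Miyaura pathway) instead of the metallate shift; slow oxidative addition or reductive elimination at the α-methyl-substituted alkenyl bromide; inhibition by bromide; insufficient enantioface discrimination. Fallback: the same C8'–C7' bond is made at the ketone oxidation level. Iodide 22 is lithiated (t-BuLi, −78 °C) and acylated with N-methoxy-N-methylacetamide to give (E)-4,8-dimethylnona-3,7-dien-2-one F1. Its kinetic lithium enolate (LiHMDS, −78 °C, deprotonation at the methyl group) is joined to bromide 17 by Pd-catalysed α-alkenylation of a ketone enolate (Pd(dba)2, P(t-Bu)3, THF, rt), giving the β,γ-unsaturated dienone (6E,10E,14E)-2,6,10,14-tetramethyl-16-[3-methyl-2,5-bis(triisopropylsilyloxy)phenyl]hexadeca-2,6,10,14-tetraen-8-one F2. CBS reduction of F2 with (S)-Me-CBS and catecholborane at −78 °C (alkenyl as the large group) should set the (R)-carbinol and rejoin the route at 30.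

2. Step 8. What may go wrong: incomplete thermodynamic equilibration of the regioisomeric alkenylzirconocenes, so that part of the zirconium, and then the bromine, ends on C6'; bromination of the trisubstituted alkene by excess NBS. Fallback with full regiocontrol through silicon, setting out from alkynol 9. Treatment with n-BuLi (2.1 equiv) and TMSCl, then dilute acid to free the oxygen, gives (E)-3-methyl-7-(trimethylsilyl)hept-2-en-6-yn-1-ol F3. Hydroalumination with DIBAL-H in heptane at 55 °C puts aluminium only on the silyl-bearing carbon and, without donor solvent, gives the net anti adduct; ate formation with MeLi and methylation with MeI then give (2E,6E)-3-methyl-7-(trimethylsilyl)octa-2,6-dien-1-ol F4. Ipso-bromodesilylation of F4 with NBS in MeCN at 0 °C (retention through the β-silyl cation) returns to the route at 13.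

3. Step 10. What may go wrong: O-to-C silyl migration in the ortho-lithiated aryl silyl ether, slow coupling of the hindered arylcopper, and γ-attack on the allylic bromide. Fallback without an aryl–metal species: commercial 2-methylhydroquinone is monosilylated at its unhindered 4-hydroxyl (TIPSCl, imidazole, DMF) to give 2-methyl-4-[(triisopropylsilyl)oxy]phenol F5. Its sodium phenoxide (NaH, toluene) is C-allylated with dibromide 14 at the only free ortho position (ortho-C-alkylation of a phenoxide in a non-polar medium), giving 2-[(2E,6E)-7-bromo-3-methylocta-2,6-dien-1-yl]-6-methyl-4-[(triisopropylsilyl)oxy]phenol F6. Silylation of F6 with TIPSOTf and 2,6-lutidine returns to the route at 17.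

Further compounds
F1 | step 15 | (E)-4,8-dimethylnona-3,7-dien-2-one | CC(=O)/C=C(\C)CCC=C(C)C
F2 | step 15 | (6E,10E,14E)-2,6,10,14-tetramethyl-16-[3-methyl-2,5-bis(triisopropylsilyloxy)phenyl]hexadeca-2,6,10,14-tetraen-8-one | CC(C)=CCC/C(C)=C/C(=O)C/C(C)=C/CC/C(C)=C/Cc1cc(O[Si](C(C)C)(C(C)C)C(C)C)cc(C)c1O[Si](C(C)C)(C(C)C)C(C)C
F3 | step 8 | (E)-3-methyl-7-(trimethylsilyl)hept-2-en-6-yn-1-ol | C[Si](C)(C)C#CCC/C(C)=C/CO
F4 | step 8 | (2E,6E)-3-methyl-7-(trimethylsilyl)octa-2,6-dien-1-ol | C/C(=C\CC/C(C)=C/CO)[Si](C)(C)C
F5 | step 10 | 2-methyl-4-[(triisopropylsilyl)oxy]phenol | Cc1cc(O[Si](C(C)C)(C(C)C)C(C)C)ccc1O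
F6 | step 10 | 2-[(2E,6E)-7-bromo-3-methylocta-2,6-dien-1-yl]-6-methyl-4-[(triisopropylsilyl)oxy]phenol | C/C(Br)=C\CC/C(C)=C/Cc1cc(O[Si](C(C)C)(C(C)C)C(C)C)cc(C)c1O
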